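**Retrosynthetic overview**
- The target is reached by O-deethylation of 7-ethoxy-5-hydroxy-2-tridecylchromone.
- The strategy rests on the benzo ring (C4a, C5, C6, C7, C8, C8a): it carries meta oxygens at C5 and C7 with CH at C6 and C8, and it is fused on the C8a=C4a bond, which is the C2=C3 bond of a 4-pyranone. This ring is disconnected into a pyranonyl ketene (from a 2-diazoacetyl-4-pyranone by Wolff rearrangement) and ethoxyacetylene, with the pyranone C2=C3 bond acting as the vinyl group of a vinylketene.
- The diazoketone comes from 4-oxo-6-tridecyl-4H-pyran-2-carboxylic acid, made by Claisen condensation of heptadecane-2,4-dione with diethyl oxalate and acid cyclodehydration; the dione comes from acetylacetone dianion and 1-bromododecane.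
- Ring order: the 4-pyranone ring first (step 2), the benzo ring last (step 5).

Key step: step 5

Remark: diazomethane is assumed to be used as a fresh ethereal solution generated from N-methyl-N-nitroso-p-toluenesulfonamide, and ethoxyacetylene as its commercial solution in hexanes.

**Route**

Step 1
Reactants: 1 acetylacetone; 2 1-bromododecane
Product: 3 heptadecane-2,4-dione
Conditions: LiN(iPr)2 (2.1 equiv), THF, 0 °C; then 2 (0.9 equiv), 0 °C → rt; aq. HCl
Reagents that add atoms: none
Why: Double deprotonation gives the 1,3-dianion of acetylacetone, whose terminal carbanion is much more nucleophilic than the stabilised central carbon, so SN2 alkylation by the primary bromide should occur only at the methyl carbon (γ-alkylation of a β-diketone dianion).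

Step 2
Reactants: 3 heptadecane-2,4-dione; 4 diethyl oxalate
Product: 6 ethyl 4-oxo-6-tridecyl-4H-pyran-2-carboxylate, via triketo ester 5 (not isolated)
Conditions: NaOEt (2.2 equiv), EtOH, 0 °C → rt; then conc. HCl, EtOH, reflux
Reagents that add atoms: none
Why: Claisen condensation at the unhindered terminal methyl group (through the dianion present in equilibrium under excess ethoxide) is driven by formation of the doubly enolised 2,4,6-triketo ester, which acid then cyclodehydrates between the C2 enol oxygen and the C6 carbonyl to the 4-pyranone.

Step 3
Reactants: 6 ethyl 4-oxo-6-tridecyl-4H-pyran-2-carboxylate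
Product: 7 4-oxo-6-tridecyl-4H-pyran-2-carboxylic acid
Conditions: 6 M HCl/AcOH (1:1), 90 °C
Reagents that add atoms: water, O
Why: Acid-catalysed ester hydrolysis is chosen because the 4-pyranone ring is opened by hydroxide but is stable in hot aqueous acid, where decarboxylation of the 2-carboxylic acid does not yet occur.

Step 4
Reactants: 7 4-oxo-6-tridecyl-4H-pyran-2-carboxylic acid
Product: 9 2-(2-diazoacetyl)-6-tridecyl-4H-pyran-4-one, via acid chloride 8 (not isolated)
Conditions: (COCl)2, cat. DMF, CH2Cl2, 0 °C → rt; evaporate; then CH2N2 (1.3 equiv, Et2O), Et3N (1.1 equiv), THF, −10 → 0 °C, dark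
Reagents that add atoms: diazomethane, C=[N+]=[N-]
Why: The acid chloride has no α-hydrogen and acylates diazomethane at carbon (first stage of an Arndt–Eistert sequence), and triethylamine takes up the HCl so that only a small excess of diazomethane meets the electron-poor pyranone double bonds at low temperature.

Step 5
Reactants: 9 2-(2-diazoacetyl)-6-tridecyl-4H-pyran-4-one; 10 ethoxyacetylene
Product: 15 7-ethoxy-5-hydroxy-2-tridecyl-4H-chromen-4-one, via pyranonylketene 11 (not isolated), via ethoxycyclobutenone 12 (not isolated), via dienylketene 13 (not isolated), via cyclohexadienone tautomer 14 (not isolated)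
Conditions: 10 (3 equiv), degassed ClCH2CH2Cl (0.05 M), hν (365 nm LED, Pyrex), rt; then 80 °C, dark
Reagents that add atoms: none
Why: Proposed new method: excitation of the diazoketone at 365 nm, where the 4-pyranone chromophore absorbs only weakly, should expel N2 with 1,2-shift of the pyranonyl group from the acyl carbon to the diazo carbon (Wolff rearrangement, forming C8–C8a) to give ketene 11, whose C=C bond is conjugated with the ring C2=C3 bond. The nucleophilic CH terminus of ethoxyacetylene attacks the ketene carbonyl carbon and the four-membered ring closes at the former diazo carbon in a regioselective (2+2) cycloaddition (C5–C6 and C7–C8) to cyclobutenone 12, which at 80 °C opens by reversible conrotatory four-electron electrocyclic cleavage to dienylketene 13. Only the geometry of 13 with the pyranonyl group cis to the ketene arm can close the benzo ring by thermal disrotatory six-electron electrocyclisation of the ketene carbon onto pyranone C3 (C4a–C5), and because the ring opening is reversible the unproductive geometry is returned through 12, after which enolisation of dienone 14 gives the chelated C5 phenol and restores the pyranone. The closest known reaction type is the photo-Wolff version of the Danheiser benzannulation of aryl and heteroaryl α-diazoketones with alkoxy- or siloxyalkynes, which has not been shown on a 4-pyranon-2-yl diazoketone. No stereocentre remains, since the single centre of racemic 12 and of 14 is lost on aromatisation. The step needs regiocontrol in the cycloaddition, which the polarisation of the ynol ether supplies (ethoxy ends at C7, meta to the new hydroxyl), and site control in the closure, which is secured because C3 is the only ring carbon next to the ketene-bearing C2 and is the nucleophilic α-carbon of a vinylogous ester with little aromatic stabilisation to lose.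

Step 6
Reactants: 15 7-ethoxy-5-hydroxy-2-tridecyl-4H-chromen-4-one
Product: 16 5,7-dihydroxy-2-tridecyl-4H-chromen-4-one
Conditions: BBr3 (4 equiv), CH2Cl2, −78 °C → rt; then MeOH, H2O
Reagents that add atoms: none
Why: BBr3 coordinates the ether oxygen and bromide cleaves the ethyl–oxygen bond by SN2 (Lewis-acid dealkylation of an aryl alkyl ether), while the chromone and the alkyl chain are inert and the 5-hydroxyl is only held as a borate until hydrolysis.

**Compound list**
1 | acetylacetone (pentane-2,4-dione) | CC(=O)CC(C)=O | starting material
2 | 1-bromododecane | CCCCCCCCCCCCBr | starting material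
3 | heptadecane-2,4-dione | CCCCCCCCCCCCCC(=O)CC(C)=O | intermediate
4 | diethyl oxalate | CCOC(=O)C(=O)OCC | starting material
5 | ethyl 2,4,6-trioxononadecanoate | CCCCCCCCCCCCCC(=O)CC(=O)CC(=O)C(=O)OCC | intermediate (not isolated)
6 | ethyl 4-oxo-6-tridecyl-4H-pyran-2-carboxylate | CCCCCCCCCCCCCc1cc(=O)cc(C(=O)OCC)o1 | intermediate
7 | 4-oxo-6-tridecyl-4H-pyran-2-carboxylic acid | CCCCCCCCCCCCCc1cc(=O)cc(C(=O)O)o1 | intermediate
8 | 4-oxo-6-tridecyl-4H-pyran-2-carbonyl chloride | CCCCCCCCCCCCCc1cc(=O)cc(C(=O)Cl)o1 | intermediate (not isolated)
9 | 2-(2-diazoacetyl)-6-tridecyl-4H-pyran-4-one | CCCCCCCCCCCCCc1cc(=O)cc(C(=O)C=[N+]=[N-])o1 | intermediate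
10 | ethoxyacetylene | CCOC#C | starting material
11 | 2-(2-oxoethenyl)-6-tridecyl-4H-pyran-4-one (pyranonylketene) | CCCCCCCCCCCCCc1cc(=O)cc(C=C=O)o1 | intermediate (not isolated)
12 | 2-(2-ethoxy-4-oxocyclobut-2-en-1-yl)-6-tridecyl-4H-pyran-4-one (racemic) | CCCCCCCCCCCCCc1cc(=O)cc(C2C(OCC)=CC2=O)o1 | intermediate (not isolated)
13 | 2-[(1E)-2-ethoxy-4-oxobuta-1,3-dien-1-yl]-6-tridecyl-4H-pyran-4-one (pyranonyl cis to the ketene arm) | CCCCCCCCCCCCCc1cc(=O)cc(/C=C(OCC)\C=C=O)o1 | intermediate (not isolated)
14 | 7-ethoxy-2-tridecyl-4aH-chromene-4,5-dione (racemic) | CCCCCCCCCCCCCC1=CC(=O)C2C(=O)C=C(OCC)C=C2O1 | intermediate (not isolated)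
15 | 7-ethoxy-5-hydroxy-2-tridecyl-4H-chromen-4-one | CCCCCCCCCCCCCc1cc(=O)c2c(O)cc(OCC)cc2o1 | intermediate
16 | 5,7-dihydroxy-2-tridecyl-4H-chromen-4-one | CCCCCCCCCCCCCc1cc(=O)c2c(O)cc(O)cc2o1 | target

**Step count**
Total step count: 6. Longest linear sequence: 6 steps (1 → 3 → 6 → 7 → 9 → 15 → 16).

**Steps most likely to fail**

1. Step 5 (proposed new method). The pyranone may photoisomerise in competition with the Wolff rearrangement, the ketene may dimerise or be captured by adventitious nucleophiles before it meets the alkyne, or the cyclobutenone may stall because ring opening and closure onto pyranone C3 are slow. The fallback sets out from 1-bromododecane 2 and comes back at target 16, using only known chemistry. Purchased 5,7-dimethoxy-2-methyl-4H-chromen-4-one (Cc1cc(=O)c2c(OC)cc(OC)cc2o1) would be deprotonated at the 2-methyl group with LiN(iPr)2 in THF at −78 °C, and the vinylogous enolate alkylated with 2 to give 5,7-dimethoxy-2-tridecyl-4H-chromen-4-one F1. Excess BBr3 in CH2Cl2 (rt to reflux) would then cleave both methyl ethers to give 16, so steps 5 and 6 are bypassed.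

2. Step 4. Diazomethane may add as a 1,3-dipole across the electron-poor pyranone double bonds, or the pyranone carbonyl oxygen may be activated during the chloride-forming stage, so that the diazoketone is formed impurely. The fallback sets out from acid chloride 8 and comes back at diazoketone 9 without diazomethane. Treatment of 8 with MeNH(OMe)·HCl and pyridine in CH2Cl2 at 0 °C would give N-methoxy-N-methyl-4-oxo-6-tridecyl-4H-pyran-2-carboxamide F2. MeMgBr (1.1 equiv) in THF at −78 °C would convert it into 2-acetyl-6-tridecyl-4H-pyran-4-one F3. Its enolate, formed with LiN(SiMe3)2 at −78 °C, would be acylated with 2,2,2-trifluoroethyl trifluoroacetate to 4,4,4-trifluoro-1-(4-oxo-6-tridecyl-4H-pyran-2-yl)butane-1,3-dione F4, which is not isolated. Methanesulfonyl azide, Et3N and water in MeCN would then effect detrifluoroacetylative diazo transfer to 9.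

3. Step 2. Acylation may occur at the C5 methylene or at C3, the latter followed by retro-Claisen acyl exchange, which would give regioisomeric or chain-truncated pyranones. The fallback sets out from acetylacetone 1 and diethyl oxalate 4 and comes back at triketo ester 5, with the order of the two C–C bond formations inverted so that the oxalylation has no regiochemical choice. Claisen condensation of symmetrical 1 with 4 (NaOEt, EtOH) would give ethyl 2,4,6-trioxoheptanoate F5. Its trianion (LiN(iPr)2, 3.1 equiv, THF, 0 °C) would be alkylated at the terminal methyl carbon by 1-bromododecane 2 (terminal alkylation of a tricarbonyl polyanion) to give 5, which is cyclised with conc. HCl in EtOH as in the second stage of step 2.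

**Further compounds**
F1 | step 5 | 5,7-dimethoxy-2-tridecyl-4H-chromen-4-one | CCCCCCCCCCCCCc1cc(=O)c2c(OC)cc(OC)cc2o1
F2 | step 4 | N-methoxy-N-methyl-4-oxo-6-tridecyl-4H-pyran-2-carboxamide | CCCCCCCCCCCCCc1cc(=O)cc(C(=O)N(C)OC)o1
F3 | step 4 | 2-acetyl-6-tridecyl-4H-pyran-4-one | CCCCCCCCCCCCCc1cc(=O)cc(C(C)=O)o1
F4 | step 4 | 4,4,4-trifluoro-1-(4-oxo-6-tridecyl-4H-pyran-2-yl)butane-1,3-dione | CCCCCCCCCCCCCc1cc(=O)cc(C(=O)CC(=O)C(F)(F)F)o1
F5 | step 2 | ethyl 2,4,6-trioxoheptanoate | CC(=O)CC(=O)CC(=O)C(=O)OCC
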